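# Proposed synthesis of CNP0313563.1 (compound 31) by rhodium-catalysed hydroacylation at the ring methylene

## Analysis of the target

Compound 31 is a diester built on a cyclopentane (ring atoms C1–C5). C1 carries an acyloxymethyl group, C2 a methyl group, C3 an acyloxy group and C5 a 1,3-dihydroxypropan-2-yl branch; C4 is the only ring CH2. The four ring stereocentres (1S,2R,3R,5R) alternate in orientation, so each neighbouring pair (C1/C2, C2/C3, C1/C5) is trans. Because this is the relaxed arrangement, C2 and C3 can be set under thermodynamic control once C1 and C5 are fixed.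

Both acyl groups are the same (3S,4E)-4-formyl-3-(2-oxoethyl)hex-4-enoyl chain. Each has one stereocentre bearing a CH2CO2R arm, a CH2CHO arm and the α-carbon of an (E)-2-ethylidene enal. These centres are too far from the ring to be controlled by it.

The sensitive groups are four aldehydes (two enolisable, two enals whose E geometry must be kept), two esters that could migrate to the free primary hydroxyls under base, and a free 1,3-diol that can form acetals with the aldehydes. The synthesis is hard for three reasons. Six stereocentres sit in three domains that do not communicate. Four hydroxyls must be differentiated two against two. The tetra-aldehyde can only be released in the last step, under conditions that spare the esters.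

The strategy rests on C4. An unsubstituted methylene between the oxygenated C3 and the branch-bearing C5 is what remains when an aldehyde C–H at C3 adds across a C5=C4H2 alkene.

## Retrosynthetic reasoning

**Unmasking (31 ⇒ 30).** The four aldehydes and the 1,3-diol are released together in the last step from 30, where every aldehyde is a dimethyl acetal and the diol is an acetonide. All five masks are acetals, so one mild aqueous acid treatment removes them and the esters are never exposed to base.

**Ester bonds (30 ⇒ 17 + 29).** Cutting the two acyl C–O bonds gives the core diol 17 and two equivalents of the acetal-protected acid 29. The cut is made here because the two chains are identical and their stereocentre cannot be influenced by the ring. The forward step is a double carbodiimide esterification; in 17 only the two hydroxyls to be acylated are free.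

**C3–O and benzyl ether (17 ⇒ 16).** The secondary alcohol is traced to ketone 16 and the primary alcohol to its benzyl ether. One dissolving-metal step should reduce the ketone to the more stable alcohol (trans to the C2 methyl) and remove the benzyl group. A carbonyl at C3 also makes C2 epimerisable, so the C1/C2 trans relationship is thermodynamically secured.

**C3–C4 bond, the key disconnection (16 ⇒ 15).** Cutting the bond between the carbonyl carbon and the ring CH2 opens the ring to the pent-4-enal 15. The former C4 becomes the terminus of a 1,1-disubstituted alkene and the former C5 its substituted carbon. No other ring bond can be cut without adding functionality that must later be removed. The forward reaction is an atom-economical isomerisation that must close the ring and create the C5 stereocentre trans to the C1 arm.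

**Aldehyde, methyl and alkenyl bonds (15 ⇒ 14 ⇒ 12 ⇒ 8 + 11).** Aldehyde 15 comes from ester 14 by partial reduction. The C2–CH3 bond of 14 is cut back to ester 12; the forward enolate methylation is steered by the neighbouring stereocentre. The bond between that stereocentre and the alkenyl carbon is cut to alkenylboronate 8 and enoate 11. The forward step is a rhodium-catalysed asymmetric conjugate addition, which sets the one core stereocentre that has no thermodynamic preference.

**Small building blocks (8 ⇒ 7 ⇒ 5 ⇒ 3 ⇒ 2 ⇒ 1; 11 ⇒ 9 + 10).** Boronate 8 derives from enol triflate 7 of methyl ketone 5. Ketone 5 comes from ester 3, the product of acetonide formation and mono-dealkoxycarbonylation of malonate 1 via 2. The 1,3-diol is thus present and protected from the first step. Enoate 11 is the Wittig product of aldehyde 9 and ylide 10.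

**Side-chain acid (29 ⇒ 28 ⇒ 27 ⇒ 26 ⇒ 24 ⇒ 22 + 23; 22 ⇒ 21 ⇒ 20 ⇒ 18).** Acid 29 is traced through ester 28 and aldehyde 27 to hydroxy ester 26, the ring-opened form of lactone 24. In 24 the CH2CO2R and CH2CHO arms are already differentiated as lactone carbonyl and ring CH2CH2O. Cutting the stereocentre–alkenyl bond of 24 gives lactone 23 and alkenylboronate 22. The boronate carries the ethylidene with its geometry fixed and comes from crotonaldehyde 18 through bromoenal 20 and acetal 21.

## Alternatives that were turned down

**Alternative 1: hetero-Diels–Alder dihydropyran as a masked dialdehyde chain.** This plan disconnects inside the side chain: the bond from the chain stereocentre to the CH2 of the CH2CHO arm, plus one C–O bond. In the forward sense a silyloxy-substituted enal acts as a 1-oxadiene and combines with a simple vinyl ether under a chiral Lewis acid of trivalent chromium. The product is cis-2-ethoxy-4-[2-(tert-butyldimethylsilyloxy)ethyl]-3,4-dihydro-2H-pyran (A1).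

- For it: one catalytic cycloaddition on unhindered partners sets the chain stereocentre and delivers the two aldehyde carbons in different masked forms (ring acetal and enol ether). No hindered alkenyl metal is needed.
- Against it: the ethylidene must still be attached to the enol-ether carbon of A1 by a condensation with E control. The silyloxyethyl arm must be oxidised to the acid. Above all, it leaves the cyclopentane and four of the six stereocentres unaddressed.
- Comparison: for the chain stereocentre alone it is as strong as, or stronger than, the conjugate addition used here in step 15. The chosen strategy instead spends its key step on the ring and brings in the ethylidene enal as one unit with geometry fixed in 20.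

**Alternative 2: twofold rhodium-catalysed alkenyl conjugate addition on the core bis-enoate.** Both stereocentre–alkenyl bonds of the chains are cut after the core has been acylated with an achiral enoic acid. In the forward sense two alkenylrhodium species, generated from an alkenylboronic acid under a rhodium–bisphosphine catalyst, add to the two enoate β-carbons. The product is the core bis(β-alkenyl ester) A2, with the enal carbons as allylic silyl ethers and the saturated aldehydes as diethyl acetals.

- For it: it is the most convergent plan and needs no separate chiral acid. It is clearly better in step economy for the chains.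
- Against it: acyclic enoates are the least reactive acceptor class and the alkenylboron is α-branched. Both additions must succeed on one advanced molecule. Any face-selectivity error gives diastereomers that differ only at remote centres and are hard to separate. The allylic silyl ethers must afterwards be cleaved and oxidised next to acetals. It also builds no ring bond.
- Comparison: the chosen route uses the same reaction type early, on the small cyclic acceptor 23, where failure is cheap and enantiopurity can be checked before coupling.

**Alternative 3: amine-catalysed intramolecular Michael closure of the cyclopentane.** The ring bond C1–C5 is cut. In the forward sense the enamine from an aldehyde and a diarylprolinol silyl ether attacks a tethered alkylidene malonate. The product is dimethyl 2-[(1R,2S,3R,4R)-2-formyl-3-methyl-4-(tert-butyldimethylsilyloxy)cyclopentyl]malonate (A3).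

- For it: the ring and two stereocentres (C1 and C5) are made in one metal-free step, against one stereocentre in the chosen key step. The malonate maps directly onto the 1,3-diol. The C3 oxygen is already in place, so no ketone reduction is needed.
- Against it: the open-chain precursor must already carry the C2 methyl and C3 silyloxy centres. It contains a γ-branched alkylidene malonate prone to deconjugation. After reduction, the formyl group and the malonate of A3 become three primary alcohols that must be told apart.
- Comparison: the chosen route differentiates these oxygens from the first step (benzyl ether against acetonide). It needs only one stereocentre set by a catalyst before the key step; C2 and C3 then follow thermodynamically from the C3 carbonyl.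

Key step: step 10

Assumption: (S)-BINAP in steps 7, 10 and 15 is taken, from the usual face-selection models, as the ligand enantiomer that gives the configurations drawn. If a step shows the opposite sense, the mirror-image ligand is used with no other change.

## Route

**Step 1**
Reactants: 1 diethyl bis(hydroxymethyl)malonate
Product: 2 diethyl 2,2-dimethyl-1,3-dioxane-5,5-dicarboxylate
Conditions: Me2C(OMe)2, TsOH·H2O (cat.), acetone, rt
Reagents that add atoms: 2,2-dimethoxypropane, COC(C)(C)OC
Why: Acid-catalysed transacetalisation closes an unstrained six-membered acetonide on the 1,3-diol, which stays masked until the last step.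

**Step 2**
Reactants: 2 diethyl 2,2-dimethyl-1,3-dioxane-5,5-dicarboxylate
Product: 3 ethyl 2,2-dimethyl-1,3-dioxane-5-carboxylate
Conditions: NaCl, H2O, DMSO, 160 °C
Reagents that add atoms: none
Why: Krapcho dealkoxycarbonylation: chloride dealkylates one ester of the geminal diester, CO2 is lost and the carbanion is protonated by water; the neutral medium leaves the acetonide intact.

**Step 3**
Reactants: 3 ethyl 2,2-dimethyl-1,3-dioxane-5-carboxylate
Product: 5 1-(2,2-dimethyl-1,3-dioxan-5-yl)ethan-1-one, via Weinreb amide 4 (not isolated)
Conditions: MeNHOMe·HCl, i-PrMgCl, THF, −20 °C; then MeMgBr, −20 → 0 °C; aq. NH4Cl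
Reagents that add atoms: methylmagnesium bromide, C[Mg]Br; N,O-dimethylhydroxylamine hydrochloride, CNOC.Cl (its atoms stay in 4 only)
Why: The magnesium amide converts the ester into the Weinreb amide in the flask, and the chelated tetrahedral adduct with the methyl Grignard reagent stops at the ketone stage; the mild quench avoids β-alkoxide loss from the product.

**Step 4**
Reactants: 5 1-(2,2-dimethyl-1,3-dioxan-5-yl)ethan-1-one
Product: 7 1-(2,2-dimethyl-1,3-dioxan-5-yl)ethenyl trifluoromethanesulfonate, via lithium enolate 6 (not isolated)
Conditions: LiN(i-Pr)2, THF, −78 °C; then N-(5-chloropyridin-2-yl)bis(trifluoromethanesulfonimide), −78 → −20 °C; aq. NH4Cl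
Reagents that add atoms: N-(5-chloropyridin-2-yl)bis(trifluoromethanesulfonimide), FC(F)(F)S(=O)(=O)N(c1ccc(Cl)cn1)S(=O)(=O)C(F)(F)F
Why: Kinetic deprotonation of a methyl ketone by a hindered amide occurs at the methyl group, and O-sulfonylation traps the terminal enolate as the enol triflate; keeping the enolate cold prevents equilibration to the ring-methine enolate, which would expel a β-alkoxide.

**Step 5**
Reactants: 7 1-(2,2-dimethyl-1,3-dioxan-5-yl)ethenyl trifluoromethanesulfonate
Product: 8 2-[1-(2,2-dimethyl-1,3-dioxan-5-yl)ethenyl]-4,4,5,5-tetramethyl-1,3,2-dioxaborolane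
Conditions: B2pin2, PdCl2(PPh3)2 (3 mol %), PPh3 (6 mol %), KOPh, toluene, 50 °C
Reagents that add atoms: bis(pinacolato)diboron, CC1(C)OB(OC1(C)C)B1OC(C)(C)C(C)(C)O1
Why: Miyaura borylation of a 1-alkenyl triflate: oxidative addition to zerovalent palladium, phenoxide-assisted transmetalation from the diboron and reductive elimination; the weak base spares the acetonide and avoids coupling of the product with the triflate.

**Step 6**
Reactants: 9 benzyloxyacetaldehyde; 10 ethyl (triphenylphosphoranylidene)acetate
Product: 11 ethyl (2E)-4-(benzyloxy)but-2-enoate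
Conditions: CH2Cl2, rt
Reagents that add atoms: none
Why: Wittig olefination with a stabilised ylide is under thermodynamic control of the oxaphosphetane and should give the E enoate.

**Step 7**
Reactants: 8 2-[1-(2,2-dimethyl-1,3-dioxan-5-yl)ethenyl]-4,4,5,5-tetramethyl-1,3,2-dioxaborolane; 11 ethyl (2E)-4-(benzyloxy)but-2-enoate
Product: 12 ethyl (3R)-4-(benzyloxy)-3-[1-(2,2-dimethyl-1,3-dioxan-5-yl)ethenyl]butanoate
Conditions: [Rh(OH)((S)-BINAP)]2 (3 mol %), KOH (0.3 equiv), 1,4-dioxane/H2O (10:1), 60 °C
Reagents that add atoms: none
Why: Hayashi–Miyaura reaction: the alkenyl group passes from boron to the hydroxorhodium–BINAP species, adds to the β-carbon of the enoate bound through its α-si face, and the oxa-π-allylrhodium is hydrolysed. The ligand alone sets C3 as R (the future ring C1).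

**Step 8**
Reactants: 12 ethyl (3R)-4-(benzyloxy)-3-[1-(2,2-dimethyl-1,3-dioxan-5-yl)ethenyl]butanoate
Product: 14 ethyl (2R,3R)-4-(benzyloxy)-3-[1-(2,2-dimethyl-1,3-dioxan-5-yl)ethenyl]-2-methylbutanoate, via ester lithium enolate 13 (not isolated)
Conditions: LiN(i-Pr)2, THF, −78 °C; then MeI, DMPU, −78 → −40 °C
Reagents that add atoms: iodomethane, CI
Why: Ester enolate alkylation: with the C3–H eclipsing the enolate plane to minimise A(1,3) strain, iodomethane should approach anti to the bulky alkenyl group and set C2 as R. DMPU discourages chelation by the benzyloxy oxygen, and a C2 epimer remains correctable at the ketone stage.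

**Step 9**
Reactants: 14 ethyl (2R,3R)-4-(benzyloxy)-3-[1-(2,2-dimethyl-1,3-dioxan-5-yl)ethenyl]-2-methylbutanoate
Product: 15 (2R,3R)-3-[(benzyloxy)methyl]-4-(2,2-dimethyl-1,3-dioxan-5-yl)-2-methylpent-4-enal
Conditions: i-Bu2AlH (1.1 equiv), CH2Cl2, −78 °C; MeOH, then aq. potassium sodium tartrate
Reagents that add atoms: none
Why: Partial ester reduction: the aluminium hemiacetal formed with one hydride equivalent is stable at −78 °C and releases the aldehyde only on work-up; the neutral tartrate work-up protects the α-centre and the acetonide.

**Step 10 (key step)**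
Reactants: 15 (2R,3R)-3-[(benzyloxy)methyl]-4-(2,2-dimethyl-1,3-dioxan-5-yl)-2-methylpent-4-enal
Product: 16 (2R,3S,4R)-3-[(benzyloxy)methyl]-4-(2,2-dimethyl-1,3-dioxan-5-yl)-2-methylcyclopentan-1-one
Conditions: [Rh(nbd)((S)-BINAP)]BF4 (5 mol %), activated with H2 then purged with Ar, acetone, 25 °C
Reagents that add atoms: none
Why: Oxidative addition of the aldehyde C–H bond of 15 to the cationic monovalent rhodium–BINAP fragment gives an acyl hydride of trivalent rhodium; the pendant 1,1-disubstituted alkene binds, hydride migrates to its substituted carbon, and the six-membered acyl–alkyl rhodacycle undergoes C–C reductive elimination. The closest known reaction type is the cationic rhodium–bisphosphine-catalysed intramolecular hydroacylation of 4-substituted and 3,4-disubstituted pent-4-enals to cyclopentanones. The ring closes between the former aldehyde carbon and the terminal alkene carbon, formally a 5-endo-trig closure (both alkene carbons end up in the ring), which is possible only because the bond forms by reductive elimination from the six-membered metallacycle. The one new stereocentre, C4 of 16 (ring C5 of the target), is created in the hydride migration. Its face is chosen by the (S)-BINAP pocket, reinforced by the resident C3 substituent, which takes a pseudo-equatorial place in the metallacycle, trans to the dioxanyl group. Regioselectivity (hydride to the internal carbon, rhodium to CH2) is needed and is secured by the 1,1-disubstitution, which disfavours a tertiary alkyl–rhodium and a four-membered ring. Chemoselectivity against decarbonylation is needed and is secured by the chelating bisphosphine on a cationic centre with weakly bound acetone, so that alkene insertion outruns CO extrusion. The ethers and the acetonide are spectators, and C2 is not touched under these neutral conditions.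

**Step 11**
Reactants: 16 (2R,3S,4R)-3-[(benzyloxy)methyl]-4-(2,2-dimethyl-1,3-dioxan-5-yl)-2-methylcyclopentan-1-one
Product: 17 (1R,2R,3S,4R)-4-(2,2-dimethyl-1,3-dioxan-5-yl)-3-(hydroxymethyl)-2-methylcyclopentan-1-ol
Conditions: Li, NH3(l)/THF, t-BuOH, −78 → −33 °C; then NH4Cl
Reagents that add atoms: none
Why: Dissolving-metal reduction: two-electron reduction of the ketone gives a configurationally mobile α-oxido carbanion that should be protonated to the more stable alcohol, setting C1 of 17 as R with the oxygen trans to the C2 methyl. The same reagent cleaves the benzyl ether by benzylic C–O reduction, and the acetonide is inert.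

**Step 12**
Reactants: 18 (E)-crotonaldehyde
Product: 20 (2Z)-2-bromobut-2-enal, via 2,3-dibromobutanal 19 (not isolated)
Conditions: Br2, CH2Cl2, 0 °C; then Et3N, 0 °C → rt
Reagents that add atoms: bromine, BrBr
Why: Bromine adds across the alkene, and the amine removes the acidic α-hydrogen with loss of the β-bromide (E1cB); the more stable isomer, with the methyl group trans to the formyl group, should result.

**Step 13**
Reactants: 20 (2Z)-2-bromobut-2-enal
Product: 21 (2Z)-2-bromo-1,1-dimethoxybut-2-ene
Conditions: HC(OMe)3, MeOH, TsOH·H2O (cat.), rt; NaHCO3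
Reagents that add atoms: trimethyl orthoformate, COC(OC)OC
Why: Acid-catalysed acetalisation driven by the orthoformate as water scavenger; the α-bromine deactivates the alkene towards conjugate addition of methanol, so only the carbonyl reacts and the geometry is kept.

**Step 14**
Reactants: 21 (2Z)-2-bromo-1,1-dimethoxybut-2-ene
Product: 22 2-[(2E)-1,1-dimethoxybut-2-en-2-yl]-4,4,5,5-tetramethyl-1,3,2-dioxaborolane
Conditions: B2pin2, PdCl2(PPh3)2 (3 mol %), PPh3 (6 mol %), KOPh, toluene, 50 °C
Reagents that add atoms: bis(pinacolato)diboron, CC1(C)OB(OC1(C)C)B1OC(C)(C)C(C)(C)O1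
Why: Miyaura borylation of a 1-alkenyl bromide proceeds with retention of alkene geometry (the descriptor changes from Z to E only because boron ranks below carbon); the acetal is stable to the weakly basic medium.

**Step 15**
Reactants: 22 2-[(2E)-1,1-dimethoxybut-2-en-2-yl]-4,4,5,5-tetramethyl-1,3,2-dioxaborolane; 23 5,6-dihydro-2H-pyran-2-one
Product: 24 (4S)-4-[(2E)-1,1-dimethoxybut-2-en-2-yl]oxan-2-one
Conditions: [Rh(OH)((S)-BINAP)]2 (3 mol %), 1,4-dioxane/H2O (10:1), 80 °C
Reagents that add atoms: none
Why: Hayashi–Miyaura reaction on a cyclic enoate, the most reliable ester acceptor class: the alkenylrhodium–BINAP species adds to the α-si face of the lactone with retention of alkene geometry and sets C4 as S. Base-free conditions keep the lactone closed and the acetal intact.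

**Step 16**
Reactants: 24 (4S)-4-[(2E)-1,1-dimethoxybut-2-en-2-yl]oxan-2-one
Product: 26 methyl (3S,4E)-4-(dimethoxymethyl)-3-(2-hydroxyethyl)hex-4-enoate, via potassium carboxylate 25 (not isolated)
Conditions: KOH (1.0 equiv), MeOH/H2O, 0 °C → rt; concentrate; then MeI, DMF, rt
Reagents that add atoms: potassium hydroxide, [K+].[OH-]; iodomethane, CI
Why: Saponification opens the lactone irreversibly, and O-alkylation of the carboxylate under neutral conditions gives the hydroxy ester without an acid or base that would re-close it; the alcohol is not alkylated without a stronger base.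

**Step 17**
Reactants: 26 methyl (3S,4E)-4-(dimethoxymethyl)-3-(2-hydroxyethyl)hex-4-enoate
Product: 27 methyl (3S,4E)-4-(dimethoxymethyl)-3-(2-oxoethyl)hex-4-enoate
Conditions: (COCl)2, DMSO, CH2Cl2, −78 °C; then Et3N, −78 → 0 °C
Reagents that add atoms: none
Why: Swern oxidation stops at the aldehyde, runs under non-acidic conditions that keep the acetal, and is cold enough to prevent lactonisation of 26.

**Step 18**
Reactants: 27 methyl (3S,4E)-4-(dimethoxymethyl)-3-(2-oxoethyl)hex-4-enoate
Product: 28 methyl (3S,4E)-3-(2,2-dimethoxyethyl)-4-(dimethoxymethyl)hex-4-enoate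
Conditions: HC(OMe)3, MeOH, PPTS (cat.), rt
Reagents that add atoms: trimethyl orthoformate, COC(OC)OC
Why: Mild acetalisation of the saturated aldehyde; the existing acetal is also a dimethyl acetal, so exchange with the solvent changes nothing.

**Step 19**
Reactants: 28 methyl (3S,4E)-3-(2,2-dimethoxyethyl)-4-(dimethoxymethyl)hex-4-enoate
Product: 29 (3S,4E)-3-(2,2-dimethoxyethyl)-4-(dimethoxymethyl)hex-4-enoic acid
Conditions: LiOH, THF/MeOH/H2O, 0 °C → rt; then cold 0.5 M HCl to pH 5
Reagents that add atoms: lithium hydroxide, [Li+].[OH-]
Why: Saponification of an unhindered methyl ester; the stereocentre is β to the carboxyl and cannot epimerise, and brief cold acidification to pH 5 frees the acid without acetal hydrolysis.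

**Step 20**
Reactants: 17 (1R,2R,3S,4R)-4-(2,2-dimethyl-1,3-dioxan-5-yl)-3-(hydroxymethyl)-2-methylcyclopentan-1-ol; 29 (3S,4E)-3-(2,2-dimethoxyethyl)-4-(dimethoxymethyl)hex-4-enoic acid (2.4 equiv)
Product: 30 [(1S,2R,3R,5R)-3-{[(3S,4E)-3-(2,2-dimethoxyethyl)-4-(dimethoxymethyl)hex-4-enoyl]oxy}-5-(2,2-dimethyl-1,3-dioxan-5-yl)-2-methylcyclopentyl]methyl (3S,4E)-3-(2,2-dimethoxyethyl)-4-(dimethoxymethyl)hex-4-enoate
Conditions: DCC, DMAP (cat.), CH2Cl2, 0 °C → rt
Reagents that add atoms: none
Why: Steglich esterification: the acylpyridinium formed from the O-acylisourea acylates the primary and then the secondary hydroxyl; no stereocentre is at risk because the acid has no α-stereocentre and the carbinol C–O bonds are not broken.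

**Step 21**
Reactants: 30 (the protected diester of step 20)
Product: 31 [(1S,2R,3R,5R)-5-(1,3-dihydroxypropan-2-yl)-3-{[(3S,4E)-4-formyl-3-(2-oxoethyl)hex-4-enoyl]oxy}-2-methylcyclopentyl]methyl (3S,4E)-4-formyl-3-(2-oxoethyl)hex-4-enoate
Conditions: 1 M HCl (aq)/THF (1:3), 0 °C → rt; NaHCO3
Reagents that add atoms: water, O
Why: Specific acid-catalysed hydrolysis of the four dimethyl acetals and the acetonide through oxocarbenium ions; esters are stable to dilute acid at room temperature, and the thermodynamically preferred E ethylidene and the non-acidic chain stereocentre should be unaffected.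

## Compound list

1 | diethyl bis(hydroxymethyl)malonate | OCC(CO)(C(=O)OCC)C(=O)OCC | starting material
2 | diethyl 2,2-dimethyl-1,3-dioxane-5,5-dicarboxylate | CCOC(=O)C1(C(=O)OCC)COC(C)(C)OC1 | intermediate
3 | ethyl 2,2-dimethyl-1,3-dioxane-5-carboxylate | CCOC(=O)C1COC(C)(C)OC1 | intermediate
4 | N-methoxy-N,2,2-trimethyl-1,3-dioxane-5-carboxamide (Weinreb amide, not isolated) | CON(C)C(=O)C1COC(C)(C)OC1 | intermediate
5 | 1-(2,2-dimethyl-1,3-dioxan-5-yl)ethan-1-one | CC(=O)C1COC(C)(C)OC1 | intermediate
6 | lithium 1-(2,2-dimethyl-1,3-dioxan-5-yl)ethen-1-olate (not isolated) | [Li]OC(=C)C1COC(C)(C)OC1 | intermediate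
7 | 1-(2,2-dimethyl-1,3-dioxan-5-yl)ethenyl trifluoromethanesulfonate | C=C(OS(=O)(=O)C(F)(F)F)C1COC(C)(C)OC1 | intermediate
8 | 2-[1-(2,2-dimethyl-1,3-dioxan-5-yl)ethenyl]-4,4,5,5-tetramethyl-1,3,2-dioxaborolane | C=C(B1OC(C)(C)C(C)(C)O1)C2COC(C)(C)OC2 | intermediate
9 | benzyloxyacetaldehyde | O=CCOCc1ccccc1 | starting material
10 | ethyl (triphenylphosphoranylidene)acetate | CCOC(=O)C=P(c1ccccc1)(c1ccccc1)c1ccccc1 | starting material
11 | ethyl (2E)-4-(benzyloxy)but-2-enoate | CCOC(=O)/C=C/COCc1ccccc1 | intermediate
12 | ethyl (3R)-4-(benzyloxy)-3-[1-(2,2-dimethyl-1,3-dioxan-5-yl)ethenyl]butanoate | CCOC(=O)C[C@@H](COCc1ccccc1)C(=C)C1COC(C)(C)OC1 | intermediate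
13 | lithium enolate of 12, O-lithium trans to C3 (not isolated) | CCO/C(O[Li])=C\[C@@H](COCc1ccccc1)C(=C)C1COC(C)(C)OC1 | intermediate
14 | ethyl (2R,3R)-4-(benzyloxy)-3-[1-(2,2-dimethyl-1,3-dioxan-5-yl)ethenyl]-2-methylbutanoate | CCOC(=O)[C@H](C)[C@@H](COCc1ccccc1)C(=C)C1COC(C)(C)OC1 | intermediate
15 | (2R,3R)-3-[(benzyloxy)methyl]-4-(2,2-dimethyl-1,3-dioxan-5-yl)-2-methylpent-4-enal | O=C[C@H](C)[C@@H](COCc1ccccc1)C(=C)C1COC(C)(C)OC1 | intermediate
16 | (2R,3S,4R)-3-[(benzyloxy)methyl]-4-(2,2-dimethyl-1,3-dioxan-5-yl)-2-methylcyclopentan-1-one | c1ccccc1COC[C@@H]2[C@@H](C)C(=O)C[C@H]2C3COC(C)(C)OC3 | intermediate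
17 | (1R,2R,3S,4R)-4-(2,2-dimethyl-1,3-dioxan-5-yl)-3-(hydroxymethyl)-2-methylcyclopentan-1-ol | OC[C@@H]1[C@@H](C)[C@H](O)C[C@H]1C2COC(C)(C)OC2 | intermediate
18 | (E)-crotonaldehyde | C/C=C/C=O | starting material
19 | rac-(2R,3S)-2,3-dibromobutanal, anti-addition product, one enantiomer drawn (not isolated) | C[C@@H](Br)[C@@H](Br)C=O | intermediate
20 | (2Z)-2-bromobut-2-enal | C/C=C(/C=O)Br | intermediate
21 | (2Z)-2-bromo-1,1-dimethoxybut-2-ene | C/C=C(/C(OC)OC)Br | intermediate
22 | 2-[(2E)-1,1-dimethoxybut-2-en-2-yl]-4,4,5,5-tetramethyl-1,3,2-dioxaborolane | C/C=C(/C(OC)OC)B1OC(C)(C)C(C)(C)O1 | intermediate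
23 | 5,6-dihydro-2H-pyran-2-one | O=C1C=CCCO1 | starting material
24 | (4S)-4-[(2E)-1,1-dimethoxybut-2-en-2-yl]oxan-2-one | C/C=C(/C(OC)OC)[C@H]1CCOC(=O)C1 | intermediate
25 | potassium (3S,4E)-4-(dimethoxymethyl)-3-(2-hydroxyethyl)hex-4-enoate (not isolated) | C/C=C(/C(OC)OC)[C@@H](CCO)CC(=O)[O-].[K+] | intermediate
26 | methyl (3S,4E)-4-(dimethoxymethyl)-3-(2-hydroxyethyl)hex-4-enoate | C/C=C(/C(OC)OC)[C@@H](CCO)CC(=O)OC | intermediate
27 | methyl (3S,4E)-4-(dimethoxymethyl)-3-(2-oxoethyl)hex-4-enoate | C/C=C(/C(OC)OC)[C@@H](CC=O)CC(=O)OC | intermediate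
28 | methyl (3S,4E)-3-(2,2-dimethoxyethyl)-4-(dimethoxymethyl)hex-4-enoate | C/C=C(/C(OC)OC)[C@@H](CC(OC)OC)CC(=O)OC | intermediate
29 | (3S,4E)-3-(2,2-dimethoxyethyl)-4-(dimethoxymethyl)hex-4-enoic acid | C/C=C(/C(OC)OC)[C@@H](CC(OC)OC)CC(=O)O | intermediate
30 | [(1S,2R,3R,5R)-3-{[(3S,4E)-3-(2,2-dimethoxyethyl)-4-(dimethoxymethyl)hex-4-enoyl]oxy}-5-(2,2-dimethyl-1,3-dioxan-5-yl)-2-methylcyclopentyl]methyl (3S,4E)-3-(2,2-dimethoxyethyl)-4-(dimethoxymethyl)hex-4-enoate | C/C=C(/C(OC)OC)[C@@H](CC(OC)OC)CC(=O)OC[C@@H]1[C@@H](C)[C@H](OC(=O)C[C@H](CC(OC)OC)/C(C(OC)OC)=C\C)C[C@H]1C2COC(C)(C)OC2 | intermediate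
31 | [(1S,2R,3R,5R)-5-(1,3-dihydroxypropan-2-yl)-3-{[(3S,4E)-4-formyl-3-(2-oxoethyl)hex-4-enoyl]oxy}-2-methylcyclopentyl]methyl (3S,4E)-4-formyl-3-(2-oxoethyl)hex-4-enoate | C/C=C(/C=O)[C@@H](CC=O)CC(=O)OC[C@@H]1[C@@H](C)[C@H](OC(=O)C[C@H](CC=O)/C(C=O)=C\C)C[C@H]1C(CO)CO | target

## Step count and least certain steps

Total: 21 steps. Longest linear sequence: 12 steps (steps 1–5, 7–11, 20, 21, from 1). The side-chain branch is steps 12–19 and the enoate branch is step 6.

**Step 10 (key step).** The cyclisation may be diverted by decarbonylation of the acyl rhodium hydride, or by migration of the 1,1-disubstituted double bond through reversible hydride insertion. The ring may also close with insufficient facial discrimination if ligand and substrate bias are mismatched, because the alkene carries a bulky secondary substituent and the aldehyde is α-branched.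

**Step 7.** Transmetalation and insertion may be slow for an α-branched alkenylboronate on an acyclic enoate. Protodeboronation, base-induced isomerisation of the γ-alkoxy enoate or ester hydrolysis could then take over, and face selectivity on an acyclic acceptor may be incomplete.

Fallback: an auxiliary-controlled cuprate addition. Ketone 5 is condensed with 2,4,6-triisopropylbenzenesulfonohydrazide to the hydrazone N'-[1-(2,2-dimethyl-1,3-dioxan-5-yl)ethylidene]-2,4,6-triisopropylbenzenesulfonohydrazide F1. A Shapiro reaction with n-BuLi gives the alkenyllithium, which is transmetalated with MgBr2·OEt2 and CuBr·SMe2. Aldehyde 9 is converted by Horner–Wadsworth–Emmons olefination with the diethyl phosphonoacetyl imide of (S)-4-phenyloxazolidin-2-one into (4S)-3-[(2E)-4-(benzyloxy)but-2-enoyl]-4-phenyloxazolidin-2-one F2. Addition of the alkenylcopper reagent to F2, anti to the phenyl group of the chelated imide, should give (4S)-3-{(3R)-4-(benzyloxy)-3-[1-(2,2-dimethyl-1,3-dioxan-5-yl)ethenyl]butanoyl}-4-phenyloxazolidin-2-one F3. Ethanolysis with BrMgOEt returns to the route at 12.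

**Step 8.** The methylation may show poor facial selectivity if chelation of lithium by the benzyloxy oxygen competes with the A(1,3)-controlled open transition state, giving the C2 epimer.

Fallback: stereocontrol is moved from kinetic alkylation to thermodynamic equilibration. Starting from 12, the epimer ethyl (2S,3R)-4-(benzyloxy)-3-[1-(2,2-dimethyl-1,3-dioxan-5-yl)ethenyl]-2-methylbutanoate F4 is carried through steps 9 and 10. This gives (2S,3R)-3-[(benzyloxy)methyl]-4-(2,2-dimethyl-1,3-dioxan-5-yl)-2-methylpent-4-enal F5 and then (2S,3S,4R)-3-[(benzyloxy)methyl]-4-(2,2-dimethyl-1,3-dioxan-5-yl)-2-methylcyclopentan-1-one F6. Treatment with DBU in CH2Cl2 epimerises the centre α to the ketone to the all-trans isomer, returning to the route at 16.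

**Step 15.** The trisubstituted alkenyl pinacol boronate may transfer slowly to rhodium under base-free conditions, so that protodeboronation or hydrolytic opening of the lactone at 80 °C competes.

Fallback: an auxiliary-controlled cuprate addition that also removes the lactone-opening sequence. Bromide 21 undergoes bromine–lithium exchange with t-BuLi at −78 °C and transmetalation with MgBr2·OEt2 and CuBr·SMe2. The reagent is added to (4R)-3-[(2E)-5,5-dimethoxypent-2-enoyl]-4-phenyloxazolidin-2-one F7, made separately by Horner–Wadsworth–Emmons olefination of 3,3-dimethoxypropanal with the phosphonoacetyl imide of (R)-4-phenyloxazolidin-2-one. The product is (4R)-3-[(3S,4E)-3-(2,2-dimethoxyethyl)-4-(dimethoxymethyl)hex-4-enoyl]-4-phenyloxazolidin-2-one F8. Cleavage with LiOH and H2O2 returns to the route at 29, replacing steps 14–19.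

**Step 11.** Protonation of the ketone-derived carbanion may not discriminate well between the two faces of a cyclopentane, because energy differences between epimeric cyclopentanols are small and the 1,3-related C4 branch also weighs in. The C1 epimer of 17 could therefore form in quantity.

Fallback: the alcohol is made with the opposite configuration and inverted during acylation. Ketone 16 is reduced with LiBH(s-Bu)3 at −78 °C, anti to the α-methyl group, to (1S,2R,3S,4R)-3-[(benzyloxy)methyl]-4-(2,2-dimethyl-1,3-dioxan-5-yl)-2-methylcyclopentan-1-ol F9. Hydrogenolysis (H2, Pd/C, EtOAc) gives (1S,2R,3S,4R)-4-(2,2-dimethyl-1,3-dioxan-5-yl)-3-(hydroxymethyl)-2-methylcyclopentan-1-ol F10. A double Mitsunobu esterification with 29, PPh3 and DIAD acylates the primary hydroxyl and the secondary one with inversion, returning to the route at 30.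

## Further compounds

F1 | step 7 | N'-[(1E)-1-(2,2-dimethyl-1,3-dioxan-5-yl)ethylidene]-2,4,6-triisopropylbenzenesulfonohydrazide | C/C(=N\NS(=O)(=O)c1c(C(C)C)cc(C(C)C)cc1C(C)C)C1COC(C)(C)OC1
F2 | step 7 | (4S)-3-[(2E)-4-(benzyloxy)but-2-enoyl]-4-phenyloxazolidin-2-one | O=C(/C=C/COCc1ccccc1)N1C(=O)OC[C@@H]1c1ccccc1
F3 | step 7 | (4S)-3-{(3R)-4-(benzyloxy)-3-[1-(2,2-dimethyl-1,3-dioxan-5-yl)ethenyl]butanoyl}-4-phenyloxazolidin-2-one | O=C(C[C@@H](COCc1ccccc1)C(=C)C1COC(C)(C)OC1)N1C(=O)OC[C@@H]1c1ccccc1
F4 | step 8 | ethyl (2S,3R)-4-(benzyloxy)-3-[1-(2,2-dimethyl-1,3-dioxan-5-yl)ethenyl]-2-methylbutanoate | CCOC(=O)[C@@H](C)[C@@H](COCc1ccccc1)C(=C)C1COC(C)(C)OC1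
F5 | step 8 | (2S,3R)-3-[(benzyloxy)methyl]-4-(2,2-dimethyl-1,3-dioxan-5-yl)-2-methylpent-4-enal | O=C[C@@H](C)[C@@H](COCc1ccccc1)C(=C)C1COC(C)(C)OC1
F6 | step 8 | (2S,3S,4R)-3-[(benzyloxy)methyl]-4-(2,2-dimethyl-1,3-dioxan-5-yl)-2-methylcyclopentan-1-one | c1ccccc1COC[C@@H]2[C@H](C)C(=O)C[C@H]2C3COC(C)(C)OC3
F7 | step 15 | (4R)-3-[(2E)-5,5-dimethoxypent-2-enoyl]-4-phenyloxazolidin-2-one | COC(OC)C/C=C/C(=O)N1C(=O)OC[C@H]1c1ccccc1
F8 | step 15 | (4R)-3-[(3S,4E)-3-(2,2-dimethoxyethyl)-4-(dimethoxymethyl)hex-4-enoyl]-4-phenyloxazolidin-2-one | C/C=C(/C(OC)OC)[C@@H](CC(OC)OC)CC(=O)N1C(=O)OC[C@H]1c1ccccc1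
F9 | step 11 | (1S,2R,3S,4R)-3-[(benzyloxy)methyl]-4-(2,2-dimethyl-1,3-dioxan-5-yl)-2-methylcyclopentan-1-ol | c1ccccc1COC[C@@H]2[C@@H](C)[C@@H](O)C[C@H]2C3COC(C)(C)OC3
F10 | step 11 | (1S,2R,3S,4R)-4-(2,2-dimethyl-1,3-dioxan-5-yl)-3-(hydroxymethyl)-2-methylcyclopentan-1-ol | OC[C@@H]1[C@@H](C)[C@@H](O)C[C@H]1C2COC(C)(C)OC2
A1 | alternative 1 | (2R,4R)-cis-2-ethoxy-4-[2-(tert-butyldimethylsilyloxy)ethyl]-3,4-dihydro-2H-pyran | CC(C)(C)[Si](C)(C)OCC[C@@H]1C[C@H](OCC)OC=C1
A2 | alternative 2 | [(1S,2R,3R,5R)-3-({(3S,4E)-4-[(tert-butyldimethylsilyloxy)methyl]-3-(2,2-diethoxyethyl)hex-4-enoyl}oxy)-5-(2,2-dimethyl-1,3-dioxan-5-yl)-2-methylcyclopentyl]methyl (3S,4E)-4-[(tert-butyldimethylsilyloxy)methyl]-3-(2,2-diethoxyethyl)hex-4-enoate | C/C=C(/CO[Si](C)(C)C(C)(C)C)[C@@H](CC(OCC)OCC)CC(=O)OC[C@@H]1[C@@H](C)[C@H](OC(=O)C[C@H](CC(OCC)OCC)/C(CO[Si](C)(C)C(C)(C)C)=C\C)C[C@H]1C2COC(C)(C)OC2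
A3 | alternative 3 | dimethyl 2-[(1R,2S,3R,4R)-2-formyl-3-methyl-4-(tert-butyldimethylsilyloxy)cyclopentyl]malonate | O=C[C@@H]1[C@@H](C)[C@H](O[Si](C)(C)C(C)(C)C)C[C@H]1C(C(=O)OC)C(=O)OC
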